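The runs were computed with constants of no real substance; noise was put on by code.

I reckoned this flask with a ratio: the nucleophile's rate of loss divided by the electrophile's. Time dropped out of that ratio, which left the nucleophile lost per electrophile lost.

| flask | electrophile | nucleophile | remark | time |
|---|---|---|---|---|
| grey | 0.034 M | 0.15 M | run made earlier |  |
| east | 0.050 M | 0.150 M |  | 8.0 h |
| west | 0.050 M | 0.220 M |  | 8.0 h |
| north-west | 0.050 M | 0.340 M |  | 8.0 h |

- grey (time / min: electrophile / %, target / %): 8.00: 99.0, 0.6; 12.0: 97.6, 3.8; 20.0: 93.9, 3.6; 40.0: 91.9, 9.9; 60.0: 87.4, 13.3; 90.0: 81.0, 19.2

(each reading ± 1 percentage point)

- part of the electrophile that has reacted at the end, east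
- part of the electrophile that has reacted at the end, west
- part of the electrophile that has reacted at the end, north-west
- what raising the concentration of nucleophile from its lowest to its highest value here does to the part of the electrophile that has reacted (changes below 5 percentage points count as none) (it falls / no change / it rises)

- what was read earlier has a scatter of 1 percentage point, one standard deviation

The grey run gave no readings of the nucleophile. After 90.0 min it had the electrophile at 81.0% and the target at 19.2%, so I read one target per electrophile lost. Assuming first order in each partner, I read a rate constant of 0.0156 /M/min, with the scatter of that reading.

Two extremes could be solved. In the first, the pseudo-first-order limit, I held the nucleophile at its charge and reckoned 67.5% for east and 92.2% for north-west. In the second, I let two nucleophile go per electrophile, one into the target and one bound by whatever left the electrophile. East then had a drain of 66.7%, the drain being two nucleophile per electrophile charged, over the nucleophile charged. The share of nucleophile left was then the whole minus the drain times the part reacted, at any moment. Putting that line into the rate law gave 57.7% for east, 72.8% for west and 87.7% for north-west. I took the real flask to lie between the extremes, with the ratio somewhere from none to two. The gap was wider in east than in north-west, whose drain was 29.4%. I committed to the second, cautious end.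

The forecast, taking “first order in each partner”, gave 63% (55% to 71%) for east, 77% for west and 90% for north-west, and said it rises; my east stood lower.

East gave 57.9%, west 72.9% and north-west 87.7%; from lowest to highest nucleophile it rises, by 30 percentage points.

    electrophile + nucleophile → acid set free + target (k = 2.60 × 10⁻⁴ /M/s)
    nucleophile + acid set free ⇌ protonated nucleophile, settled at all times (K = 200 /M)

In east at 8.00 h, protonated nucleophile stood at 0.0275 M beside 0.0289 M of target. The drain applied to the part reacted left 61.4% of the nucleophile, and east had 62% of its charge still free.

With 0.20 M of electrophile in north-west's recipe, the drain was 118%, and the same line gave 67.2% reacted and 20.7% of the nucleophile left. That flask gave 67.9% and 23%.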